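**Strategy.** Everything rests on cutting the enone between its carbonyl carbon and the alkene. In the benzofuranone the C7 phenol oxygen lies 1,5 to that ketone carbon (O–C7–C6–CH2–CH2–C=O). The ketone carbon is therefore carried as the carbonyl of a six-membered aryl lactone (a chroman-2-one ring) on the finished arene, which already bears the ester and acetal of the future hydroxyphthalide. (E)-Undec-1-enyllithium opens this lactone: one operation forms the acyl–alkenyl bond, joins the C11 and C17 fragments and frees the phenol. The same lactone earlier tethers the C3 unit and serves as the diene oxygen in an Alder–Rickert arene construction. Formylation and a dynamic kinetic resolution of the lactol finish the route.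

Key step: step 6

Assumption: C3 is a hemiacylal carbon that can epimerise through the ring-opened 2-formylbenzoate; it is taken to hold its configuration in neutral, aprotic, base-free media, so it is fixed as an O-acyl derivative and unmasked last without breaking either C3–O bond.

**Step 1**
Reactants: 1 3,3-diethoxyprop-1-yne
Product: 3 ethyl 4,4-diethoxybut-2-ynoate, via lithium acetylide 2 (not isolated)
Conditions: n-BuLi, THF, −78 °C; then ClCO2Et, −78 → 0 °C
Reagents that add atoms: ethyl chloroformate, CCOC(=O)Cl
Why: C-acylation of a lithium acetylide with a chloroformate (alkynoate synthesis) is clean at low temperature and the diethyl acetal is inert to base.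

**Step 2**
Reactants: 4 cyclohexane-1,3-dione; 5 acryloyl chloride
Product: 6 3,4,7,8-tetrahydro-2H-chromene-2,5(6H)-dione (enol δ-lactone)
Conditions: DMAP (20 mol %), iPr2NEt, CH2Cl2, 0 °C → rt
Reagents that add atoms: none
Why: Lewis-base-catalysed Michael addition–lactonisation (formal [3+3] annulation) should occur, in which the dione C2 adds to the β-carbon of the acryloyl pyridinium ion and the enol oxygen then closes the six-membered lactone, any O-acrylate formed first being returned to the same ion pair by DMAP.

**Step 3**
Reactants: 6 3,4,7,8-tetrahydro-2H-chromene-2,5(6H)-dione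
Product: 7 5-(trimethylsilyloxy)-3,4,7,8-tetrahydro-2H-chromen-2-one (cross-conjugated silyl dienol ether, diene C6=C5–C4a=C8a; used crude)
Conditions: TMSOTf, Et3N, Et2O, 0 °C
Reagents that add atoms: trimethylsilyl triflate, C[Si](C)(C)OS(=O)(=O)C(F)(F)F
Why: soft enolisation (silyl triflate/amine) should silylate the more Lewis-basic ketone and remove the α′-proton at C6 to give the 2-silyloxy-1,3-diene, the lactone enolising far more slowly.

**Step 4**
Reactants: 7 5-(trimethylsilyloxy)-3,4,7,8-tetrahydro-2H-chromen-2-one; 3 ethyl 4,4-diethoxybut-2-ynoate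
Product: 10 ethyl 7-(diethoxymethyl)-5-hydroxy-2-oxo-3,4-dihydro-2H-chromene-8-carboxylate, via bicyclooctadiene adduct 8 (not isolated), via aryl silyl ether 9 (not isolated)
Conditions: neat, BHT (cat.), 150 °C, sealed tube; then MeOH, AcOH (cat.), rt
Reagents that add atoms: none
Why: an Alder–Rickert sequence is expected, in which Diels–Alder addition across C6/C8a (the nucleophilic terminus C6 bonding to the ester β-carbon, which places CO2Et next to the lactone oxygen) is followed by retro-Diels–Alder loss of the C7–C8 bridge as ethene, and methanolysis then frees the phenol.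

**Step 5**
Reactants: 11 undec-1-yne
Product: 13 (E)-1-iodoundec-1-ene, via alkenylzirconocene 12 (not isolated)
Conditions: Cp2Zr(H)Cl, THF, rt; then I2, 0 °C
Reagents that add atoms: iodine, II
Why: hydrozirconation adds Zr–H syn with zirconium on the terminal carbon and iodinolysis of the C–Zr bond proceeds with retention, which fixes the E alkene.

**Step 6**
Reactants: 10 ethyl 7-(diethoxymethyl)-5-hydroxy-2-oxo-3,4-dihydro-2H-chromene-8-carboxylate; 13 (E)-1-iodoundec-1-ene
Product: 17 ethyl 6-(diethoxymethyl)-2,4-dihydroxy-3-[(4E)-3-oxotetradec-4-en-1-yl]benzoate, via sodium phenoxide 14 (not isolated), via alkenyllithium 15 (not isolated), via hemiketal alkoxide 16 (not isolated)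
Conditions: 10, NaH, THF, 0 → −78 °C; 13, t-BuLi (2 equiv), Et2O, −78 °C; 15 added to 14, −78 °C; AcOH, −78 °C → rt
Reagents that add atoms: none
Why: The alkenyllithium, formed from 13 by iodine–lithium exchange with retention of the E geometry, adds to the aryl δ-lactone carbonyl (C2 of the chromanone) to give the cyclic hemiketal alkoxide 16, which on protonation opens to the enone and the phenol (the future C7–OH), so the acyl–alkenyl bond is made and the temporary ring is removed in one operation. The closest known reaction type is the mono-addition of organolithium reagents to lactones, 3,4-dihydrocoumarins included, which stops at the 2-substituted chroman-2-ol/γ-(2-hydroxyaryl) ketone stage. No ring is closed and no stereocentre is created; the only stereochemical element, the E alkene, is carried over unchanged from 13. The step needs mono-addition and site selectivity: 16 should keep the ketone masked until the cold acetic acid quench, inverse addition keeps the lactone in excess, the ethyl ester is flanked by two ortho substituents and deactivated by the para phenoxide, and the acetal is inert. Phenoxide 14 can translactonise onto the other flanking oxygen, but both lactone isomers would open to the same product 17.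

**Step 7**
Reactants: 17 ethyl 6-(diethoxymethyl)-2,4-dihydroxy-3-[(4E)-3-oxotetradec-4-en-1-yl]benzoate
Product: 18 racemic 3,5,7-trihydroxy-6-[(4E)-3-oxotetradec-4-en-1-yl]-2-benzofuran-1(3H)-one
Conditions: 2 M HCl, THF, 45 °C
Reagents that add atoms: water, O
Why: acid-catalysed acetal hydrolysis followed by lactonisation with neighbouring-group participation (the electron-rich ester carbonyl oxygen captures the protonated aldehyde and ethanol is lost) should give the 3-hydroxyphthalide, whose new C3 centre is formed racemic and is set in step 9.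

**Step 8**
Reactants: 18 racemic 3,5,7-trihydroxy-6-[(4E)-3-oxotetradec-4-en-1-yl]-2-benzofuran-1(3H)-one
Product: 19 racemic 3,5,7-trihydroxy-1-oxo-6-[(4E)-3-oxotetradec-4-en-1-yl]-1,3-dihydro-2-benzofuran-4-carbaldehyde
Conditions: Cl2CHOMe, TiCl4, CH2Cl2, −78 → −20 °C; 1 M HCl work-up
Reagents that add atoms: dichloromethyl methyl ether, COC(Cl)Cl; water, O
Why: Rieche formylation (Friedel–Crafts type) can only attack C4, the sole unsubstituted ring carbon, which is ortho to the C5 titanium phenoxide and para to the C7 oxygen, while the electron-poor enone alkene should not react at low temperature and the lactol is restored by the hydrolytic work-up.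

**Step 9**
Reactants: 19 racemic 3,5,7-trihydroxy-1-oxo-6-[(4E)-3-oxotetradec-4-en-1-yl]-1,3-dihydro-2-benzofuran-4-carbaldehyde
Product: 20 (3R)-3-acetoxy-5,7-dihydroxy-1-oxo-6-[(4E)-3-oxotetradec-4-en-1-yl]-1,3-dihydro-2-benzofuran-4-carbaldehyde
Conditions: chiral acyl-transfer catalyst (4-arylpyridine N-oxide or isothiourea type, 5 mol %, antipode that gives 3R), Ac2O (1.1 equiv), iPr2NEt, CHCl3, −20 °C
Reagents that add atoms: acetic anhydride, CC(=O)OC(C)=O
Why: in this acylative dynamic kinetic resolution of a 3-hydroxyphthalide, base-mediated ring–chain tautomerism should interconvert the lactol enantiomers faster than acyl transfer, so the chiral catalyst–acyl ion pair sets C3 as R, while the two chelated, doubly ortho-substituted phenols should react more slowly.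

**Step 10**
Reactants: 20 (3R)-3-acetoxy-5,7-dihydroxy-1-oxo-6-[(4E)-3-oxotetradec-4-en-1-yl]-1,3-dihydro-2-benzofuran-4-carbaldehyde
Product: 21 (3R)-3,5,7-trihydroxy-1-oxo-6-[(4E)-3-oxotetradec-4-en-1-yl]-1,3-dihydro-2-benzofuran-4-carbaldehyde
Conditions: immobilised Candida antarctica lipase B, n-BuOH, MTBE, 30 °C; filter, evaporate below 30 °C
Reagents that add atoms: none
Why: lipase-catalysed transesterification cleaves the acyl–oxygen bond through an acyl-enzyme, so neither C3–O bond is broken and the 3R configuration should be retained, and the neutral aprotic medium avoids the ring-opened carboxylate through which the lactol would racemise.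

**Compound list**

1 | 3,3-diethoxyprop-1-yne | C#CC(OCC)OCC | starting material
2 | lithium 3,3-diethoxyprop-1-yn-1-ide | [Li]C#CC(OCC)OCC | intermediate
3 | ethyl 4,4-diethoxybut-2-ynoate | CCOC(=O)C#CC(OCC)OCC | intermediate
4 | cyclohexane-1,3-dione | O=C1CCCC(=O)C1 | starting material
5 | acryloyl chloride | C=CC(=O)Cl | starting material
6 | 3,4,7,8-tetrahydro-2H-chromene-2,5(6H)-dione | O=C1CCC2=C(CCCC2=O)O1 | intermediate
7 | 5-(trimethylsilyloxy)-3,4,7,8-tetrahydro-2H-chromen-2-one | O=C1CCC2=C(CCC=C2O[Si](C)(C)C)O1 | intermediate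
8 | bicyclo[2.2.2]octadiene Diels–Alder adduct of 7 and 3 (racemic; bonds C6–Cβ and C8a–Cα, ethano bridge C7–C8) | CCOC(=O)C1=C(C(OCC)OCC)C2CCC13OC(=O)CCC3=C2O[Si](C)(C)C | intermediate
9 | ethyl 7-(diethoxymethyl)-2-oxo-5-(trimethylsilyloxy)-3,4-dihydro-2H-chromene-8-carboxylate | CCOC(=O)c1c(C(OCC)OCC)cc(O[Si](C)(C)C)c2CCC(=O)Oc12 | intermediate
10 | ethyl 7-(diethoxymethyl)-5-hydroxy-2-oxo-3,4-dihydro-2H-chromene-8-carboxylate | CCOC(=O)c1c(C(OCC)OCC)cc(O)c2CCC(=O)Oc12 | intermediate
11 | undec-1-yne | CCCCCCCCCC#C | starting material
12 | chlorobis(cyclopentadienyl)[(E)-undec-1-enyl]zirconium | CCCCCCCCC/C=C/[Zr](Cl)(C1C=CC=C1)C1C=CC=C1 | intermediate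
13 | (E)-1-iodoundec-1-ene | CCCCCCCCC/C=C/I | intermediate
14 | sodium phenoxide of 10 | CCOC(=O)c1c(C(OCC)OCC)cc([O-])c2CCC(=O)Oc12.[Na+] | intermediate
15 | (E)-undec-1-enyllithium | CCCCCCCCC/C=C/[Li] | intermediate
16 | lithium sodium salt of the 2-[(E)-undec-1-enyl]chroman-2-ol adduct (racemic hemiketal alkoxide) | CCCCCCCCC/C=C/C1([O-])CCc2c([O-])cc(C(OCC)OCC)c(C(=O)OCC)c2O1.[Li+].[Na+] | intermediate
17 | ethyl 6-(diethoxymethyl)-2,4-dihydroxy-3-[(4E)-3-oxotetradec-4-en-1-yl]benzoate | CCCCCCCCC/C=C/C(=O)CCc1c(O)cc(C(OCC)OCC)c(C(=O)OCC)c1O | intermediate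
18 | racemic 3,5,7-trihydroxy-6-[(4E)-3-oxotetradec-4-en-1-yl]-2-benzofuran-1(3H)-one | CCCCCCCCC/C=C/C(=O)CCc1c(O)cc2c(c1O)C(=O)OC2O | intermediate
19 | racemic 3,5,7-trihydroxy-1-oxo-6-[(4E)-3-oxotetradec-4-en-1-yl]-1,3-dihydro-2-benzofuran-4-carbaldehyde | CCCCCCCCC/C=C/C(=O)CCc1c(O)c(C=O)c2c(c1O)C(=O)OC2O | intermediate
20 | (3R)-3-acetoxy-5,7-dihydroxy-1-oxo-6-[(4E)-3-oxotetradec-4-en-1-yl]-1,3-dihydro-2-benzofuran-4-carbaldehyde | CCCCCCCCC/C=C/C(=O)CCc1c(O)c(C=O)c2c(c1O)C(=O)O[C@H]2OC(C)=O | intermediate
21 | (3R)-3,5,7-trihydroxy-1-oxo-6-[(4E)-3-oxotetradec-4-en-1-yl]-1,3-dihydro-2-benzofuran-4-carbaldehyde | CCCCCCCCC/C=C/C(=O)CCc1c(O)c(C=O)c2c(c1O)C(=O)O[C@H]2O | target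

**Totals**

Total step count: 10. Longest linear sequence: 8 steps (steps 2, 3, 4, 6, 7, 8, 9, 10).

**Steps most likely to fail**

Step 6. The hemiketal alkoxide may collapse to the enone before the quench and take up a second alkenyl group, or the organolithium may act as a base on the lactone α-CH2 (ring-opening through a ketene without C–C bond formation). Fallback: setting out from 10, aminolysis of the lactone with MeNH(OMe)·HCl and i-PrMgCl (THF, −20 °C) would give the Weinreb amide F1. After deprotonation of its two phenols with NaH, addition of 15 would stop at the chelated tetrahedral intermediate and give 17 on acidic work-up, where the route is rejoined.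

Step 9. Acyl transfer may discriminate poorly between the lactol enantiomers on this hexasubstituted ring, or acylation of the phenols may compete. Fallback: setting out from 19, unselective acetylation (Ac2O, pyridine, 0 °C) would give the racemic acetate F2. Preparative chromatography on a chiral stationary phase would separate it into 20 and the (3S)-acetate F3. F3 would be hydrolysed (aqueous NaHCO3, THF) back to racemic 19 and recycled; the route is rejoined at 20.

Step 10. The lipase may not accept the (3R)-acylal, or the liberated lactol may lose configuration by ring–chain tautomerism before isolation. Fallback: setting out from 19, the protocol of step 9 would be run with pent-4-enoic anhydride to give the (3R)-pent-4-enoate F4. Iodine in THF–water (pH 3 buffer, 0 °C) would then trigger iodolactonisation of the acyl group and release the lactol by acyl–oxygen cleavage under weakly acidic, base-free conditions, which rejoins the route at 21.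

**Further compounds**

F1 | step 6 | ethyl 6-(diethoxymethyl)-2,4-dihydroxy-3-{3-[methoxy(methyl)amino]-3-oxopropyl}benzoate | CON(C)C(=O)CCc1c(O)cc(C(OCC)OCC)c(C(=O)OCC)c1O
F2 | step 9 | racemic 3-acetoxy-5,7-dihydroxy-1-oxo-6-[(4E)-3-oxotetradec-4-en-1-yl]-1,3-dihydro-2-benzofuran-4-carbaldehyde | CCCCCCCCC/C=C/C(=O)CCc1c(O)c(C=O)c2c(c1O)C(=O)OC2OC(C)=O
F3 | step 9 | (3S)-3-acetoxy-5,7-dihydroxy-1-oxo-6-[(4E)-3-oxotetradec-4-en-1-yl]-1,3-dihydro-2-benzofuran-4-carbaldehyde | CCCCCCCCC/C=C/C(=O)CCc1c(O)c(C=O)c2c(c1O)C(=O)O[C@@H]2OC(C)=O
F4 | step 10 | (3R)-4-formyl-5,7-dihydroxy-1-oxo-6-[(4E)-3-oxotetradec-4-en-1-yl]-1,3-dihydro-2-benzofuran-3-yl pent-4-enoate | CCCCCCCCC/C=C/C(=O)CCc1c(O)c(C=O)c2c(c1O)C(=O)O[C@H]2OC(=O)CCC=C
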